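The charges let at most 90.0 % of the Ja become Wu, for each Wu costs one Zu, and Ly, the limiting reagent, was charged at less than Ja.

    Zu ⇌ Ly, rate k1*([Zu] - [Ly]/K1) per volume of the first phase (K1 = 0.43, k1 = 0.0458 s⁻¹)
    Ja + Zu → Wu (k2 = 0.292 M⁻¹ s⁻¹)
    Zu + Wu → Ez (k3 = 0.488 M⁻¹ s⁻¹)
    2 Zu → Gu (k4 = 0.275 M⁻¹ s⁻¹)
    Ja ⇌ Xi (K5 = 1.78, k5 = 7.43 × 10⁻⁴ s⁻¹)

Ja 0.053 M; Ly 0.0477 M; time 80 s; volume of the second phase over the first 0.50

- a doubled species enters its step squared and goes two at a time
- in the second phase: Ly; everything else is in the first
- charges count per volume of the first phase; a concentration in a rate is the amount of a species over the volume of its own phase; every rate counts per litre of the first phase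
- run time (flask): 80 s

- how much Wu there is at 80 s, in percent of the Ja charged
- the change that raises the amount of Wu at 80 s, in percent of the Ja charged most ("none" if none brings more than 2 percentage points) (Saturday's / Tuesday's / none)
- amount of Wu at 80 s, in percent of the Ja charged, after Tuesday's

**First instants.** I reckoned this flask by hand. Ly and Zu came to their partition with a half-life of 2.68 s, much shorter than the 45 s half-life of Zu against Ja as charged. So I took the uptake as instant, with 82.3 % of the reagent standing as Zu from the start.

**The middle.** Zu then leaked two ways. The first went in proportion to Zu: Ja took it, and Wu took it 1.67 times as readily, the selectivity factor. As Ja fell and Wu rose, I held their joint pull at its starting value. The second, the pairing of Zu to Gu, went with Zu squared and on my figures began faster than the first. The step to Xi relaxes in 9.96 min, much longer than the run, so I dropped it. Summing the two leaks over the time gave 0.411 for the dose, the rate constant of Ja + Zu times the mean of Zu times the time. The curve of Zu is replaced by that mean, and e to the minus dose is the fraction of Ja which that step spares.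

**The end.** On paper that spared 66.3 % of the Ja. Wu is the difference between e to the minus dose and e to the minus selectivity factor times dose, over the selectivity factor less one: 23.8 %. Tuesday's, doubling the Ly, gave a dose of 0.660 and Wu of 27.6 %. Saturday's, doubling the transfer coefficient of the uptake, left my instant uptake untouched, so I named Tuesday's.

**The forecast.** It gave 22.5 % of Wu, named Tuesday's and put Wu after that change at 26.5 %, holding that “much of the gain is lost to the squared Zu loss and to Wu overreaction”. My figure for Tuesday's stood above it.

**The run.** The simulated flask gave 23.1 % of Wu. Tuesday's won with 3.9 percentage points, reaching 26.9 %, against 0.046 points for Saturday's.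

**Dose again.** The net turnover of Ja + Zu, 32.6 % of the Ja charged, reads back, Xi left aside, as a dose of about 0.395 in this flask, against my 0.411. For the neighbour with 0.13 M of Ja the rule gives a dose of 0.271 and Wu of 18.9 %; that flask stood at 18.4 %. In the first flask, part of what Wu lacks went to Ez: with the loss of Zu + Wu to Ez struck out, Wu rose from 23.1 % to 34.4 %.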